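**Plan**

- Retrosynthetic cuts, in order: flavanone C2–C3 (carbene C–H insertion), the diazo group on C3 (diazo transfer to the ring A acetyl group), O1–CH2 (Mitsunobu ether), and the C3'–C8'' biaryl bond (Suzuki coupling). This leaves acacetin, 3-bromo-4-hydroxybenzaldehyde and 2',6'-dihydroxy-4'-methoxyacetophenone.
- Forward: the flavone rings come ready-made in acacetin. The biaryl is joined first, ring A is attached through O1, its acetyl group becomes a diazomethyl ketone, and ring C of the flavanone closes last.
- Enabling feature: flavanone C2 is bonded to O1 and is benzylic to ring B. In the open-chain O1–CH2–ring B ether its C–H bonds are therefore doubly activated toward a carbene generated at C3 on the ring A acyl group.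
- Stereochemistry: the single stereocentre (2S) is set in the ring closure by the chiral dirhodium carboxylate, which selects one of the two enantiotopic benzylic hydrogens. The two deprotections that follow are buffered or neutral and should not open ring C.

Key step: step 11

Assumption: the enantiomer of Rh2(PTTL)4 (dirhodium tetrakis[N-phthaloyl-tert-leucinate]) is chosen to deliver the 2S product.

Assumption: 2',6'-dihydroxy-4'-methoxyacetophenone (10) is a purchased material.

Locants: unprimed = chromanone part of the flavanone half, one prime = its ring B, two primes = chromone part of the flavone half, three primes = its anisyl ring. "ArCH2" below stands for the 4-benzyloxy-3-(5-benzyloxy-7,4'-dimethoxyflavon-8-yl)benzyl group.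

**Route**

Step 1
Reactants: 1 acacetin (5,7-dihydroxy-4'-methoxyflavone)
Product: 2 5-hydroxy-7,4'-dimethoxyflavone
Conditions: MeI (1.1 equiv), K2CO3, acetone, reflux
Reagents that add atoms: iodomethane, CI
Why: Williamson methylation; the 7-OH is the acidic free phenol, while the 5-OH is held in a hydrogen bond to C4=O and should not react with one equivalent of MeI.

Step 2
Reactants: 2 5-hydroxy-7,4'-dimethoxyflavone
Product: 3 5-benzyloxy-7,4'-dimethoxyflavone
Conditions: BnBr, K2CO3, DMF, 80 °C
Reagents that add atoms: benzyl bromide, BrCc1ccccc1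
Why: Williamson benzylation of the chelated 5-OH under forcing conditions; the 5-O-alkyl group is needed to steer the following halogenation to C8.

Step 3
Reactants: 3 5-benzyloxy-7,4'-dimethoxyflavone
Product: 4 5-benzyloxy-8-iodo-7,4'-dimethoxyflavone
Conditions: NIS (1.1 equiv), CF3CO2H (cat.), MeCN, 0 °C to rt, dark
Reagents that add atoms: N-iodosuccinimide, O=C1CCC(=O)N1I
Why: electrophilic aromatic iodination; in 5,7-di-O-alkyl flavones C8 (ortho to 7-OMe and O1, para to the 5-alkoxy group) is the established site of halogenation, whereas a free 5-OH would direct to C6.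

Step 4
Reactants: 5 3-bromo-4-hydroxybenzaldehyde
Product: 6 4-benzyloxy-3-bromobenzaldehyde
Conditions: BnBr, K2CO3, DMF, rt
Reagents that add atoms: benzyl bromide, BrCc1ccccc1
Why: Williamson benzylation of an acidic para-formyl phenol.

Step 5
Reactants: 6 4-benzyloxy-3-bromobenzaldehyde
Product: 7 4-benzyloxy-3-(4,4,5,5-tetramethyl-1,3,2-dioxaborolan-2-yl)benzaldehyde
Conditions: B2pin2, Pd(dppf)Cl2 (3 mol %), KOAc, 1,4-dioxane, 90 °C
Reagents that add atoms: bis(pinacolato)diboron, CC1(C)OB(OC1(C)C)B1OC(C)(C)C(C)(C)O1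
Why: Miyaura borylation of an aryl bromide; the weak base KOAc leaves the aldehyde and the benzyl ether untouched.

Step 6
Reactants: 4 5-benzyloxy-8-iodo-7,4'-dimethoxyflavone; 7 4-benzyloxy-3-(4,4,5,5-tetramethyl-1,3,2-dioxaborolan-2-yl)benzaldehyde
Product: 8 4-benzyloxy-3-(5-benzyloxy-7,4'-dimethoxyflavon-8-yl)benzaldehyde
Conditions: Pd(OAc)2 (5 mol %), SPhos (10 mol %), K3PO4, toluene/H2O 10:1, 90 °C
Reagents that add atoms: none
Why: Suzuki–Miyaura coupling; the C8–I bond adds readily to zerovalent palladium, and the bulky, electron-rich biarylphosphine is the standard answer to a tri-ortho-substituted biaryl.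

Step 7
Reactants: 8 4-benzyloxy-3-(5-benzyloxy-7,4'-dimethoxyflavon-8-yl)benzaldehyde
Product: 9 5-benzyloxy-8-[2-benzyloxy-5-(hydroxymethyl)phenyl]-7,4'-dimethoxyflavone (ArCH2OH)
Conditions: NaBH4 (1 equiv), THF/MeOH, 0 °C
Reagents that add atoms: none
Why: chemoselective borohydride reduction of the aldehyde; the flavone carbonyl is a vinylogous ester and much less electrophilic at 0 °C.

Step 8
Reactants: 9 5-benzyloxy-8-[2-benzyloxy-5-(hydroxymethyl)phenyl]-7,4'-dimethoxyflavone; 10 2',6'-dihydroxy-4'-methoxyacetophenone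
Product: 11 2'-(ArCH2O)-6'-hydroxy-4'-methoxyacetophenone
Conditions: PPh3, DIAD, 10 (3 equiv), THF, 0 °C to rt
Reagents that add atoms: none
Why: Mitsunobu etherification of an acidic acyl phenol with a primary benzylic alcohol; the excess of symmetric 10 and the hydrogen bond that ties the remaining OH to the ketone should hold the reaction at the mono-ether.

Step 9
Reactants: 11 2'-(ArCH2O)-6'-hydroxy-4'-methoxyacetophenone
Product: 12 2'-(ArCH2O)-4'-methoxy-6'-(triisopropylsilyloxy)acetophenone
Conditions: TIPSOTf, 2,6-lutidine, CH2Cl2, −78 to 0 °C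
Reagents that add atoms: triisopropylsilyl triflate, CC(C)[Si](OS(=O)(=O)C(F)(F)F)(C(C)C)C(C)C
Why: silylation of a hydrogen-bonded phenol with a silyl triflate; triisopropylsilyl is chosen because it offers the later carbene no reachable C–H bond, shields O5 and resists migration to the enolate in step 10.

Step 10
Reactants: 12 2'-(ArCH2O)-4'-methoxy-6'-(triisopropylsilyloxy)acetophenone
Product: 14 ring A diazomethyl ketone 2-diazo-1-[2-(ArCH2O)-4-methoxy-6-(triisopropylsilyloxy)phenyl]ethanone, via trifluoroacetyl ketone 13 (not isolated)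
Conditions: LiN(SiMe3)2, THF, −78 °C; CF3CO2CH2CF3; aq. NH4Cl; then MsN3, Et3N, H2O (1 equiv), MeCN, rt
Reagents that add atoms: 2,2,2-trifluoroethyl trifluoroacetate, O=C(OCC(F)(F)F)C(F)(F)F; methanesulfonyl azide, CS(=O)(=O)N=[N+]=[N-]
Why: Danheiser detrifluoroacetylative diazo transfer (a Regitz-type deacylative transfer): the kinetic lithium enolate of the methyl ketone undergoes Claisen acylation, and the activated 1,3-diketone takes N2 from the sulfonyl azide while the trifluoroacetyl group leaves as the N-mesyl amide.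

Step 11
Reactants: 14 ring A diazomethyl ketone
Product: 15 (2S)-4',5''-di-O-benzyl-5-O-triisopropylsilyl derivative of the target
Conditions: Rh2(PTTL)4 (2 mol %, the enantiomer that delivers the 2S flavanone), CH2Cl2, 0 °C, slow addition of 14 to the catalyst, final 0.01 M
Reagents that add atoms: none
Why: The dirhodium tetracarboxylate expels N2 from 14 to give an electrophilic rhodium carbene at the future C3, which inserts through a concerted, asynchronous three-centre transition state with hydride-transfer character into a benzylic C–H bond of the O1–CH2–ring B group and so forms C2–C3. The closest known reaction type is the enantioselective dirhodium-carboxylate-catalysed intramolecular C–H insertion of ortho-alkoxyaryl diazoketones to chromanones. Ring C closes as a six-membered ring by 1,6-insertion, because the atom in the usual 1,5 position is the ether oxygen itself and carries no hydrogen. The new stereocentre C2 is set by catalyst control: the chiral pocket of the four N-phthaloyl-tert-leucinate ligands distinguishes the two enantiotopic benzylic hydrogens. The step needs insertion to outrun attack of O1 on the carbene (oxonium ylide, then [1,2]-benzyl shift to a benzofuranone) and to ignore the two remote benzyl ethers and the O5 substituent; the low basicity of an aryl ether oxygen conjugated to the acyl group, the double activation of the C–H bond by O1 and the para-benzyloxy ring B, the silyl rather than benzyl group on O5 and the high dilution should secure this.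

Step 12
Reactants: 15 (2S)-4',5''-di-O-benzyl-5-O-triisopropylsilyl derivative of the target
Product: 16 (2S)-4',5''-di-O-benzyl derivative of the target
Conditions: TBAF, AcOH (1:1), THF, 0 °C
Reagents that add atoms: none
Why: fluoride-induced cleavage of an aryl silyl ether; the acetic acid buffer keeps the medium from becoming basic, so retro-oxa-Michael opening of ring C, which would racemise C2, should not occur.

Step 13
Reactants: 16 (2S)-4',5''-di-O-benzyl derivative of the target
Product: 17 target
Conditions: H2 (1 atm), 10% Pd/C, EtOAc/THF, rt, stopped after uptake of 2 equiv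
Reagents that add atoms: none
Why: catalytic hydrogenolysis of two aryl benzyl ethers under neutral conditions, which are routinely compatible with the flavanone C2–O1 bond and the flavone C2''=C3'' bond when the reaction is stopped at the theoretical uptake.

**Compound list**

1 | acacetin (5,7-dihydroxy-4'-methoxyflavone) | COc1ccc(-c2cc(=O)c3c(O)cc(O)cc3o2)cc1 | starting material
2 | 5-hydroxy-7,4'-dimethoxyflavone | COc1ccc(-c2cc(=O)c3c(O)cc(OC)cc3o2)cc1 | intermediate
3 | 5-benzyloxy-7,4'-dimethoxyflavone | COc1ccc(-c2cc(=O)c3c(OCc4ccccc4)cc(OC)cc3o2)cc1 | intermediate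
4 | 5-benzyloxy-8-iodo-7,4'-dimethoxyflavone | COc1ccc(-c2cc(=O)c3c(OCc4ccccc4)cc(OC)c(I)c3o2)cc1 | intermediate
5 | 3-bromo-4-hydroxybenzaldehyde | O=Cc1ccc(O)c(Br)c1 | starting material
6 | 4-benzyloxy-3-bromobenzaldehyde | O=Cc1ccc(OCc2ccccc2)c(Br)c1 | intermediate
7 | 4-benzyloxy-3-(4,4,5,5-tetramethyl-1,3,2-dioxaborolan-2-yl)benzaldehyde | O=Cc1ccc(OCc2ccccc2)c(B2OC(C)(C)C(C)(C)O2)c1 | intermediate
8 | 4-benzyloxy-3-(5-benzyloxy-7,4'-dimethoxyflavon-8-yl)benzaldehyde | COc1ccc(-c2cc(=O)c3c(OCc4ccccc4)cc(OC)c(-c5cc(C=O)ccc5OCc6ccccc6)c3o2)cc1 | intermediate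
9 | 5-benzyloxy-8-[2-benzyloxy-5-(hydroxymethyl)phenyl]-7,4'-dimethoxyflavone (ArCH2OH) | COc1ccc(-c2cc(=O)c3c(OCc4ccccc4)cc(OC)c(-c5cc(CO)ccc5OCc6ccccc6)c3o2)cc1 | intermediate
10 | 2',6'-dihydroxy-4'-methoxyacetophenone | CC(=O)c1c(O)cc(OC)cc1O | starting material
11 | 2'-(ArCH2O)-6'-hydroxy-4'-methoxyacetophenone | COc1ccc(-c2cc(=O)c3c(OCc4ccccc4)cc(OC)c(-c5cc(COc7cc(OC)cc(O)c7C(C)=O)ccc5OCc6ccccc6)c3o2)cc1 | intermediate
12 | 2'-(ArCH2O)-4'-methoxy-6'-(triisopropylsilyloxy)acetophenone | COc1ccc(-c2cc(=O)c3c(OCc4ccccc4)cc(OC)c(-c5cc(COc7cc(OC)cc(O[Si](C(C)C)(C(C)C)C(C)C)c7C(C)=O)ccc5OCc6ccccc6)c3o2)cc1 | intermediate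
13 | 4,4,4-trifluoro-1-[2-(ArCH2O)-4-methoxy-6-(triisopropylsilyloxy)phenyl]butane-1,3-dione | COc1ccc(-c2cc(=O)c3c(OCc4ccccc4)cc(OC)c(-c5cc(COc7cc(OC)cc(O[Si](C(C)C)(C(C)C)C(C)C)c7C(=O)CC(=O)C(F)(F)F)ccc5OCc6ccccc6)c3o2)cc1 | intermediate (not isolated)
14 | 2-diazo-1-[2-(ArCH2O)-4-methoxy-6-(triisopropylsilyloxy)phenyl]ethanone | COc1ccc(-c2cc(=O)c3c(OCc4ccccc4)cc(OC)c(-c5cc(COc7cc(OC)cc(O[Si](C(C)C)(C(C)C)C(C)C)c7C(=O)C=[N+]=[N-])ccc5OCc6ccccc6)c3o2)cc1 | intermediate
15 | (2S)-4',5''-di-O-benzyl-5-O-triisopropylsilyl derivative of the target | COc1ccc(-c2cc(=O)c3c(OCc4ccccc4)cc(OC)c(-c5cc([C@@H]7CC(=O)c8c(O[Si](C(C)C)(C(C)C)C(C)C)cc(OC)cc8O7)ccc5OCc6ccccc6)c3o2)cc1 | intermediate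
16 | (2S)-4',5''-di-O-benzyl derivative of the target | COc1ccc(-c2cc(=O)c3c(OCc4ccccc4)cc(OC)c(-c5cc([C@@H]7CC(=O)c8c(O)cc(OC)cc8O7)ccc5OCc6ccccc6)c3o2)cc1 | intermediate
17 | target | COc1ccc(-c2cc(=O)c3c(O)cc(OC)c(-c4cc([C@@H]5CC(=O)c6c(O)cc(OC)cc6O5)ccc4O)c3o2)cc1 | target

**Step count**

Total: 13 steps. Longest linear sequence: 11 steps from acacetin (steps 1, 2, 3, 6, 7, 8, 9, 10, 11, 12, 13).

**Steps most likely to fail**

Step 11. The carbene may be captured by the lone pair of O1, giving an oxonium ylide whose electron-rich benzyl group shifts to carbon. Alternatively, the catalyst pocket may discriminate poorly between the two enantiotopic hydrogens. The fallback gives up catalyst control and closes ring C by oxa-Michael addition; it sets out from aldehyde 8 and acetophenone 10 and returns at 17. Acetophenone 10 would be mono-benzylated (BnBr, K2CO3, acetone) to 2'-benzyloxy-6'-hydroxy-4'-methoxyacetophenone F1. Claisen–Schmidt condensation of F1 with 8 (KOH, EtOH/THF, rt) would give the (E)-2'-hydroxychalcone F2. NaOAc in refluxing EtOH would cyclise it to the racemic tri-O-benzyl flavanone F3. Preparative HPLC on a chiral stationary phase would deliver the (2S)-tri-O-benzyl flavanone F4; the 2R material can be re-equilibrated through the chalcone with base and recycled. Hydrogenolysis as in step 13 would then give 17.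

Step 10. The silyl group may migrate from O5 to the neighbouring lithium enolate oxygen, or the hindered enolate may be acylated incompletely, so that little trifluoroacetyl ketone reaches the diazo transfer. The fallback avoids any metal enolate; it sets out from 12 and returns at 14. Heating 12 with N,N-dimethylformamide dimethyl acetal (toluene, 100 °C) would give the enaminone F5. Regitz-type diazo transfer to this enaminone with TsN3 (MeCN, rt) proceeds by azide cycloaddition and fragmentation of the triazoline, and would release the formamidine and leave diazoketone 14.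

Step 6. Protodeboronation of the ortho-alkoxy aryl boronate under aqueous base may outpace transmetalation onto the hindered arylpalladium iodide. The fallback replaces boron by tin in a base-free Stille coupling; it sets out from bromide 6 and returns at 8. Stannylation of 6 with (Me3Sn)2 and Pd(PPh3)4 (toluene, 100 °C) would give 4-benzyloxy-3-(trimethylstannyl)benzaldehyde F6. Coupling of F6 with iodide 4 under Pd(PPh3)4, CuI and CsF (DMF, 45 °C) would give 8.

**Further compounds**

F1 | step 11 | 2'-benzyloxy-6'-hydroxy-4'-methoxyacetophenone | CC(=O)c1c(O)cc(OC)cc1OCc1ccccc1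
F2 | step 11 | (E)-1-(2-benzyloxy-6-hydroxy-4-methoxyphenyl)-3-[4-benzyloxy-3-(5-benzyloxy-7,4'-dimethoxyflavon-8-yl)phenyl]prop-2-en-1-one | COc1ccc(-c2cc(=O)c3c(OCc4ccccc4)cc(OC)c(-c5cc(/C=C/C(=O)c7c(O)cc(OC)cc7OCc8ccccc8)ccc5OCc6ccccc6)c3o2)cc1
F3 | step 11 | racemic 5,4',5''-tri-O-benzyl derivative of the target | COc1ccc(-c2cc(=O)c3c(OCc4ccccc4)cc(OC)c(-c5cc(C7CC(=O)c8c(OCc9ccccc9)cc(OC)cc8O7)ccc5OCc6ccccc6)c3o2)cc1
F4 | step 11 | (2S)-5,4',5''-tri-O-benzyl derivative of the target | COc1ccc(-c2cc(=O)c3c(OCc4ccccc4)cc(OC)c(-c5cc([C@@H]7CC(=O)c8c(OCc9ccccc9)cc(OC)cc8O7)ccc5OCc6ccccc6)c3o2)cc1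
F5 | step 10 | (E)-3-(dimethylamino)-1-[2-(ArCH2O)-4-methoxy-6-(triisopropylsilyloxy)phenyl]prop-2-en-1-one | COc1ccc(-c2cc(=O)c3c(OCc4ccccc4)cc(OC)c(-c5cc(COc7cc(OC)cc(O[Si](C(C)C)(C(C)C)C(C)C)c7C(=O)/C=C/N(C)C)ccc5OCc6ccccc6)c3o2)cc1
F6 | step 6 | 4-benzyloxy-3-(trimethylstannyl)benzaldehyde | O=Cc1ccc(OCc2ccccc2)c([Sn](C)(C)C)c1
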